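**Retrosynthetic overview**
1. Target ⇐ free tetraol by lipase acetylation of the only unbranched CH2OH ⇐ lactone diester by one global LiAlH4 reduction.
2. Side-chain stereocentre C13 ⇐ Ru–BINAP hydrogenation of an (E)-α-alkylidene-γ-butyrolactone ⇐ Wittig reaction of a ring aldehyde with the butyrolactone ylide.
3. C8 and C9 ⇐ hydroxyl-directed syn-hydrogenation of the tetrasubstituted C8=C9 alkene of a bicyclic 1,4-diene, on the face anti to the C10 methyl.
4. Rings A and B are formed together, from an acyclic precursor, by an enantioselective intramolecular [4+2] cycloaddition of a dienyne (ethynyl group on the malonate carbon, tetrasubstituted 1,3-diene); this gives the C5=C6 alkene and the quaternary C10 directly.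
5. Dienyne ⇐ malonate alkylation and ethynylation of a chloro-diene ⇐ carbomagnesiation/Kumada coupling of a chloroalkynol ⇐ but-3-yn-1-ol + 1-bromo-3-chloropropane.

Conventions: atoms are labelled by labdane numbering of the target (C4 carries the two CH2OH groups, C5=C6 is the ring alkene, C8 is CH–CH3, C9 carries the side chain, C10 is the methyl-bearing ring-fusion carbon, C13 is the side-chain stereocentre). β is the face of the C10 methyl. The target is 8S,9S,10R,13S, with the 8-methyl, the 9-side chain and the 10-methyl all cis.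

Assumption: for the two chiral catalysts (steps 5 and 9) the ligand antipode named is the one expected to give the drawn configuration; the sense is checked on the first run and the mirror-image ligand is used if it is opposite.

Step 1
Reactants: 1 but-3-yn-1-ol; 2 1-bromo-3-chloropropane
Product: 3 7-chlorohept-3-yn-1-ol
Conditions: n-BuLi (2.1 equiv), THF, −78 to −20 °C; then 2, DMPU, −20 °C to rt
Reagents that add atoms: none
Why: The alkoxide–acetylide dianion of 1 is C-alkylated by SN2 at the more reactive C–Br end of 2 (acetylide alkylation); no stereocentre is formed.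

Step 2
Reactants: 3 7-chlorohept-3-yn-1-ol; 4 2-bromopropene
Product: 6 (3E)-7-chloro-4-methyl-3-(prop-1-en-2-yl)hept-3-en-1-ol, via alkenylmagnesium bromide 5 (not isolated)
Conditions: MeMgBr (5 equiv), Fe(acac)3 (15 mol %), THF, −78 to 0 °C; then 4 (8 equiv), PdCl2(dppf) (5 mol %), 0 to 40 °C
Reagents that add atoms: methylmagnesium bromide, C[Mg]Br
Why: Alkoxide-directed, iron-catalysed syn-carbomagnesiation puts the methyl on the distal alkyne carbon and magnesium on the proximal one (five-membered O–Mg–C chelate), and Kumada coupling with retention then fixes the tetrasubstituted alkene with the methyl cis to the isopropenyl group.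

Step 3
Reactants: 6 (3E)-7-chloro-4-methyl-3-(prop-1-en-2-yl)hept-3-en-1-ol; 7 dimethyl malonate
Product: 8 dimethyl 2-[(4E)-7-hydroxy-4-methyl-5-(prop-1-en-2-yl)hept-4-en-1-yl]propanedioate
Conditions: NaH (1.2 equiv), 7 (3 equiv), NaI (0.2 equiv), DMF, 70 °C
Reagents that add atoms: none
Why: Malonate SN2 alkylation of the primary chloride with in situ Finkelstein activation; the far more acidic malonate is deprotonated in preference to the free alcohol, and no stereocentre is involved.

Step 4
Reactants: 8 dimethyl 2-[(4E)-7-hydroxy-4-methyl-5-(prop-1-en-2-yl)hept-4-en-1-yl]propanedioate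
Product: 9 dimethyl 2-ethynyl-2-[(4E)-7-hydroxy-4-methyl-5-(prop-1-en-2-yl)hept-4-en-1-yl]propanedioate
Conditions: TMS-EBX (1.3 equiv), TBAF (1.3 equiv), THF, −78 °C to rt
Reagents that add atoms: 1-[(trimethylsilyl)ethynyl]-1,2-benziodoxol-3(1H)-one (TMS-EBX), C[Si](C)(C)C#CI1OC(=O)c2ccccc12
Why: Electrophilic ethynylation of the malonate enolate with a hypervalent-iodine alkyne-transfer reagent (conjugate addition to ethynylbenziodoxolone, loss of 2-iodobenzoate, 1,2-hydride shift of the alkylidene carbene) builds quaternary C4 with the alkyne attached; no stereocentre.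

Step 5
Reactants: 9 dimethyl 2-ethynyl-2-[(4E)-7-hydroxy-4-methyl-5-(prop-1-en-2-yl)hept-4-en-1-yl]propanedioate
Product: 10 dimethyl (4aR)-5-(2-hydroxyethyl)-4a,6-dimethyl-3,4,4a,7-tetrahydronaphthalene-1,1(2H)-dicarboxylate (rings A and B; C5=C6 and C8=C9 alkenes; quaternary C10)
Conditions: [RhCl(cod)]2 (2.5 mol %), AgSbF6 (6 mol %), (R,R)-Me-DuPhos (6 mol %), ClCH2CH2Cl (0.02 M), 60 °C
Reagents that add atoms: none
Why: Proposed new method: cationic monovalent rhodium should bind the alkyne and the diene, couple C5 with C10 oxidatively to a rhodacycle (η3-allyl over C9–C7) and reductively eliminate C6–C7, so that both rings, the C5=C6 alkene and the quaternary C10 arise in one step with the chiral diphosphine selecting the diene face (C10 R); the closest known reaction type is the rhodium- or nickel-catalysed intramolecular [4+2] cycloaddition of 1,3-dien-8-ynes, including enantioselective versions, extended here to a fully substituted diene terminus.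

Step 6
Reactants: 10 dimethyl (4aR)-5-(2-hydroxyethyl)-4a,6-dimethyl-3,4,4a,7-tetrahydronaphthalene-1,1(2H)-dicarboxylate
Product: 11 dimethyl (4aR,5S,6S)-5-(2-hydroxyethyl)-4a,6-dimethyl-3,4,4a,5,6,7-hexahydronaphthalene-1,1(2H)-dicarboxylate
Conditions: H2 (1 atm), [Ir(cod)(PCy3)(py)]PF6 (5 mol %), CH2Cl2, 0 °C to rt
Reagents that add atoms: none
Why: Hydroxyl-directed hydrogenation with Crabtree's catalyst reduces the tetrasubstituted C8=C9 alkene next to the homoallylic OH in preference to the doubly neopentyl C5=C6 alkene, and syn delivery of both hydrogens to the face anti to the angular C10 methyl makes C8–H and C9–H α, i.e. the three substituents all cis (8S,9S).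

Step 7
Reactants: 11 dimethyl (4aR,5S,6S)-5-(2-hydroxyethyl)-4a,6-dimethyl-3,4,4a,5,6,7-hexahydronaphthalene-1,1(2H)-dicarboxylate
Product: 12 dimethyl (4aR,5S,6S)-4a,6-dimethyl-5-(2-oxoethyl)-3,4,4a,5,6,7-hexahydronaphthalene-1,1(2H)-dicarboxylate
Conditions: Dess–Martin periodinane (1.3 equiv), NaHCO3, CH2Cl2, 0 °C to rt
Reagents that add atoms: none
Why: Dess–Martin oxidation of the primary alcohol to the aldehyde under buffered, non-epimerising conditions; C9 is β to the new carbonyl and cannot epimerise.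

Step 8
Reactants: 12 dimethyl (4aR,5S,6S)-4a,6-dimethyl-5-(2-oxoethyl)-3,4,4a,5,6,7-hexahydronaphthalene-1,1(2H)-dicarboxylate; 13 3-(triphenylphosphoranylidene)oxolan-2-one
Product: 14 dimethyl (4aR,5S,6S)-4a,6-dimethyl-5-[(2E)-2-(2-oxooxolan-3-ylidene)ethyl]-3,4,4a,5,6,7-hexahydronaphthalene-1,1(2H)-dicarboxylate
Conditions: 13 (1.3 equiv), toluene, 80 °C
Reagents that add atoms: none
Why: Wittig olefination with a stabilised lactone ylide gives the (E)-α-alkylidene-γ-butyrolactone (alkyl chain trans to the lactone carbonyl), the geometry needed for the next step.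

Step 9
Reactants: 14 dimethyl (4aR,5S,6S)-4a,6-dimethyl-5-[(2E)-2-(2-oxooxolan-3-ylidene)ethyl]-3,4,4a,5,6,7-hexahydronaphthalene-1,1(2H)-dicarboxylate
Product: 15 dimethyl (4aR,5S,6S)-4a,6-dimethyl-5-{2-[(3S)-2-oxooxolan-3-yl]ethyl}-3,4,4a,5,6,7-hexahydronaphthalene-1,1(2H)-dicarboxylate
Conditions: H2 (50 atm), Ru(OAc)2[(R)-BINAP] (2 mol %), CH2Cl2, 50 °C
Reagents that add atoms: none
Why: Carbonyl-directed Ru–BINAP asymmetric hydrogenation of the (E)-alkylidene lactone sets C13 as S under catalyst control, independent of the remote ring stereocentres, and leaves the hindered, unfunctionalised C5=C6 alkene untouched.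

Step 10
Reactants: 15 dimethyl (4aR,5S,6S)-4a,6-dimethyl-5-{2-[(3S)-2-oxooxolan-3-yl]ethyl}-3,4,4a,5,6,7-hexahydronaphthalene-1,1(2H)-dicarboxylate
Product: 16 (2S)-2-{2-[(1S,2S,8aR)-5,5-bis(hydroxymethyl)-2,8a-dimethyl-1,2,3,5,6,7,8,8a-octahydronaphthalen-1-yl]ethyl}butane-1,4-diol
Conditions: LiAlH4 (5 equiv), THF, 0 °C to reflux; Fieser work-up
Reagents that add atoms: none
Why: LiAlH4 reduces both hindered methyl esters and the lactone to primary alcohols in one operation (ester reduction) without touching the isolated alkene or any of the four stereocentres.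

Step 11
Reactants: 16 (2S)-2-{2-[(1S,2S,8aR)-5,5-bis(hydroxymethyl)-2,8a-dimethyl-1,2,3,5,6,7,8,8a-octahydronaphthalen-1-yl]ethyl}butane-1,4-diol
Product: 17 (3S)-5-[(1S,2S,8aR)-5,5-bis(hydroxymethyl)-2,8a-dimethyl-1,2,3,5,6,7,8,8a-octahydronaphthalen-1-yl]-3-(hydroxymethyl)pentyl acetate
Conditions: vinyl acetate (1.5 equiv), Novozym 435 (immobilised Candida antarctica lipase B), THF, 25 °C, stopped at the mono-acetate
Reagents that add atoms: vinyl acetate, CC(=O)OC=C
Why: Lipase-catalysed transesterification is very sensitive to branching next to the carbinol carbon, so only the unbranched CH2CH2OH (C15) is acetylated while the β-branched C16 and the two neopentyl C18/C19 hydroxyls stay free; no stereocentre is touched.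

**Compound list**
1 | but-3-yn-1-ol | C#CCCO | starting material
2 | 1-bromo-3-chloropropane | ClCCCBr | starting material
3 | 7-chlorohept-3-yn-1-ol | OCCC#CCCCCl | intermediate
4 | 2-bromopropene | CC(Br)=C | starting material
5 | bromomagnesium (3E)-3-(bromomagnesio)-7-chloro-4-methylhept-3-en-1-olate (alkenylmagnesium bromide, Mg on C3 cis to the C4 methyl) | Br[Mg]OCC/C([Mg]Br)=C(/C)CCCCl | intermediate
6 | (3E)-7-chloro-4-methyl-3-(prop-1-en-2-yl)hept-3-en-1-ol (isopropenyl cis to the C4 methyl) | OCC/C(C(C)=C)=C(/C)CCCCl | intermediate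
7 | dimethyl malonate | COC(=O)CC(=O)OC | starting material
8 | dimethyl 2-[(4E)-7-hydroxy-4-methyl-5-(prop-1-en-2-yl)hept-4-en-1-yl]propanedioate | COC(=O)C(C(=O)OC)CCC/C(C)=C(\CCO)C(C)=C | intermediate
9 | dimethyl 2-ethynyl-2-[(4E)-7-hydroxy-4-methyl-5-(prop-1-en-2-yl)hept-4-en-1-yl]propanedioate | C#CC(C(=O)OC)(C(=O)OC)CCC/C(C)=C(\CCO)C(C)=C | intermediate
10 | dimethyl (4aR)-5-(2-hydroxyethyl)-4a,6-dimethyl-3,4,4a,7-tetrahydronaphthalene-1,1(2H)-dicarboxylate | OCCC1=C(C)CC=C2C(C(=O)OC)(C(=O)OC)CCC[C@@]21C | intermediate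
11 | dimethyl (4aR,5S,6S)-5-(2-hydroxyethyl)-4a,6-dimethyl-3,4,4a,5,6,7-hexahydronaphthalene-1,1(2H)-dicarboxylate | OCC[C@H]1[C@@H](C)CC=C2C(C(=O)OC)(C(=O)OC)CCC[C@@]21C | intermediate
12 | dimethyl (4aR,5S,6S)-4a,6-dimethyl-5-(2-oxoethyl)-3,4,4a,5,6,7-hexahydronaphthalene-1,1(2H)-dicarboxylate | O=CC[C@H]1[C@@H](C)CC=C2C(C(=O)OC)(C(=O)OC)CCC[C@@]21C | intermediate
13 | 3-(triphenylphosphoranylidene)oxolan-2-one | O=C1OCCC1=P(c1ccccc1)(c1ccccc1)c1ccccc1 | starting material
14 | dimethyl (4aR,5S,6S)-4a,6-dimethyl-5-[(2E)-2-(2-oxooxolan-3-ylidene)ethyl]-3,4,4a,5,6,7-hexahydronaphthalene-1,1(2H)-dicarboxylate | O=C1OCC/C1=C\C[C@H]2[C@@H](C)CC=C3C(C(=O)OC)(C(=O)OC)CCC[C@@]32C | intermediate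
15 | dimethyl (4aR,5S,6S)-4a,6-dimethyl-5-{2-[(3S)-2-oxooxolan-3-yl]ethyl}-3,4,4a,5,6,7-hexahydronaphthalene-1,1(2H)-dicarboxylate | O=C1OCC[C@@H]1CC[C@H]2[C@@H](C)CC=C3C(C(=O)OC)(C(=O)OC)CCC[C@@]32C | intermediate
16 | (2S)-2-{2-[(1S,2S,8aR)-5,5-bis(hydroxymethyl)-2,8a-dimethyl-1,2,3,5,6,7,8,8a-octahydronaphthalen-1-yl]ethyl}butane-1,4-diol | OCC[C@@H](CO)CC[C@H]1[C@@H](C)CC=C2C(CO)(CO)CCC[C@@]21C | intermediate
17 | (3S)-5-[(1S,2S,8aR)-5,5-bis(hydroxymethyl)-2,8a-dimethyl-1,2,3,5,6,7,8,8a-octahydronaphthalen-1-yl]-3-(hydroxymethyl)pentyl acetate | CC(=O)OCC[C@@H](CO)CC[C@H]1[C@@H](C)CC=C2C(CO)(CO)CCC[C@@]21C | target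

**Totals and risks**
Total step count: 11. Longest linear sequence: 11 steps (fully linear from but-3-yn-1-ol).

Step 5 (most likely to fail). The catalyst may not engage the fully substituted diene terminus, or may give low enantioselectivity when forming the quaternary carbon. Fallback, from 9 back to 10: drop catalysis and run the cycloaddition as a thermal intramolecular Diels–Alder reaction (degassed toluene, BHT, 200 °C, sealed vessel; the quaternary C10 blocks aromatisation of the 1,4-diene). This gives racemic dimethyl 5-(2-hydroxyethyl)-4a,6-dimethyl-3,4,4a,7-tetrahydronaphthalene-1,1(2H)-dicarboxylate F1. F1 is resolved by preparative chromatography on a chiral stationary phase, and the (4aR) enantiomer, which is 10, goes into step 6.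

Step 6. The face selectivity rests only on the difference between the C10 methyl and the ring CH2 at C10, and the all-cis product is the more strained one, so the wrong face or a mixture is possible; the malonate esters could also direct reduction of C5=C6. Fallback, from 10 back to 11: switch from substrate direction to catalyst control. The hydroxyl is masked (TBSCl, imidazole, DMF) as dimethyl (4aR)-5-[2-(tert-butyldimethylsilyloxy)ethyl]-4a,6-dimethyl-3,4,4a,7-tetrahydronaphthalene-1,1(2H)-dicarboxylate F2. F2 is hydrogenated with a chiral iridium phosphino-oxazoline catalyst, [Ir(cod)(tBu-PHOX)]BArF, at 50 atm H2 in CH2Cl2, screening both ligand antipodes for the one matched to α-face delivery. This gives dimethyl (4aR,5S,6S)-5-[2-(tert-butyldimethylsilyloxy)ethyl]-4a,6-dimethyl-3,4,4a,5,6,7-hexahydronaphthalene-1,1(2H)-dicarboxylate F3, and TBAF in THF returns 11.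

Step 2. The carbomagnesiation itself has precedent, but the one-pot Kumada coupling of the hindered alkenylmagnesium 5 has to compete with excess MeMgBr for 2-bromopropene. Fallback, from 3 back to 6: separate the two events. The same iron-catalysed methylmagnesiation is run and 5 is quenched with I2 to give (3E)-7-chloro-3-iodo-4-methylhept-3-en-1-ol F4, which is isolated. Suzuki–Miyaura coupling of F4 with isopropenylboronic acid pinacol ester (PdCl2(dppf), K3PO4, THF–H2O, 60 °C) then gives 6 with retention of the alkene geometry.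

**Further compounds**
F1 | step 5 | racemic dimethyl 5-(2-hydroxyethyl)-4a,6-dimethyl-3,4,4a,7-tetrahydronaphthalene-1,1(2H)-dicarboxylate | OCCC1=C(C)CC=C2C(C(=O)OC)(C(=O)OC)CCCC21C
F2 | step 6 | dimethyl (4aR)-5-[2-(tert-butyldimethylsilyloxy)ethyl]-4a,6-dimethyl-3,4,4a,7-tetrahydronaphthalene-1,1(2H)-dicarboxylate | CC(C)(C)[Si](C)(C)OCCC1=C(C)CC=C2C(C(=O)OC)(C(=O)OC)CCC[C@@]21C
F3 | step 6 | dimethyl (4aR,5S,6S)-5-[2-(tert-butyldimethylsilyloxy)ethyl]-4a,6-dimethyl-3,4,4a,5,6,7-hexahydronaphthalene-1,1(2H)-dicarboxylate | CC(C)(C)[Si](C)(C)OCC[C@H]1[C@@H](C)CC=C2C(C(=O)OC)(C(=O)OC)CCC[C@@]21C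
F4 | step 2 | (3E)-7-chloro-3-iodo-4-methylhept-3-en-1-ol | OCC/C(I)=C(/C)CCCCl
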